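Ring A (C4a, C5, C6, C7, C8, C8a) is disconnected from the pyranone ring C. The feature exploited is the meta relationship of the C5 hydroxyl and the C7 oxygen on ring A, which is fused to ring C through C4a–C8a. A light-driven Wolff rearrangement and ketene–alkyne benzannulation forms C8–C8a, C5–C6, C7–C8 and C4a–C5 in one operation, delivering the 5-hydroxyl free and the 7-oxygen as a silyl ether. The precursor is a 6-aryl-4-pyranone bearing a diazoacetyl group at C2 and the benzyl-protected ring B, partnered with a silyloxyacetylene. Desilylation, hydrogenolysis and double sulfation follow.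

Key step: step 7

Assumption: the target is taken as drawn, the free bis(hydrogen sulfate); since aryl hydrogen sulfates are acid-labile, the last step ends with a cold cation exchange and the compound would best be stored as a salt.

Remark: diazomethane 10 is used as an ethereal solution generated from commercial N-methyl-N-nitroso-p-toluenesulfonamide and KOH; acetylene 13 is taken from a cylinder.

**Route**

Step 1
Reactants: 1 3-hydroxy-4-methoxyacetophenone; 2 benzyl bromide
Product: 3 3-benzyloxy-4-methoxyacetophenone
Conditions: K2CO3, DMF, 50 °C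
Reagents that add atoms: none
Why: Williamson etherification of the phenoxide should proceed cleanly, since carbonate does not enolise the aryl ketone enough to cause C-alkylation.

Step 2
Reactants: 3 3-benzyloxy-4-methoxyacetophenone; 4 ethyl acetate
Product: 5 1-(3-benzyloxy-4-methoxyphenyl)butane-1,3-dione
Conditions: NaH (2.5 equiv), 4 (excess), THF, 0 °C → reflux; then aq. HCl
Reagents that add atoms: none
Why: Crossed Claisen condensation of the ketone enolate with ethyl acetate is driven to completion by formation of the stabilised diketonate, and the benzyl and methyl ethers are inert to the base.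

Step 3
Reactants: 5 1-(3-benzyloxy-4-methoxyphenyl)butane-1,3-dione; 6 diethyl oxalate
Product: 8 ethyl 6-(3-benzyloxy-4-methoxyphenyl)-4-oxo-4H-pyran-2-carboxylate, via triketo ester 7 (not isolated)
Conditions: NaOEt (2.2 equiv), EtOH, 0 °C → rt; aq. HCl; then HCl, EtOH, 60 °C
Reagents that add atoms: none
Why: Under equilibrating Claisen conditions the diketone is acylated by the oxalate at its terminal methyl group, because only that product forms a doubly stabilised dianion (the logic of the acetone–oxalate route to chelidonic acid), and acid then cyclodehydrates the 1,3,5-tricarbonyl chain to the 4-pyranone without touching the benzyl ether.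

Step 4
Reactants: 8 ethyl 6-(3-benzyloxy-4-methoxyphenyl)-4-oxo-4H-pyran-2-carboxylate
Product: 9 6-(3-benzyloxy-4-methoxyphenyl)-4-oxo-4H-pyran-2-carboxylic acid
Conditions: LiOH·H2O (1.2 equiv), THF/H2O, 0 °C; then 1 M HCl, 40 °C
Reagents that add atoms: lithium hydroxide, [Li+].[OH-] (oxygen of the carboxyl OH)
Why: The ester next to the ring oxygen is activated and should saponify at 0 °C with near-stoichiometric hydroxide, and the acidic, slightly warm work-up recloses any pyranone that hydroxide has opened.

Step 5
Reactants: 9 6-(3-benzyloxy-4-methoxyphenyl)-4-oxo-4H-pyran-2-carboxylic acid; 10 diazomethane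
Product: 12 2-(3-benzyloxy-4-methoxyphenyl)-6-(2-diazoacetyl)-4H-pyran-4-one, via acid chloride 11 (not isolated)
Conditions: (COCl)2, DMF (cat.), CH2Cl2, 0 °C → rt; evaporate; then 10 (3 equiv), Et2O/THF, 0 °C
Reagents that add atoms: oxalyl chloride, O=C(Cl)C(=O)Cl (chlorine of intermediate 11 only)
Why: Acylation of diazomethane by the acid chloride (the first stage of an Arndt–Eistert sequence) is fast at 0 °C, excess diazomethane removes the HCl, and the short cold contact avoids dipolar cycloaddition to the pyranone double bonds.

Step 6
Reactants: 13 acetylene; 14 triisopropylsilyl trifluoromethanesulfonate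
Product: 17 (triisopropylsilyloxy)acetylene, via lithium acetylide 15 (not isolated), via lithium ethynolate 16 (not isolated)
Conditions: 13 (excess), n-BuLi, THF, −78 °C; LiOOt-Bu (from t-BuOOH and LiN(SiMe3)2), −78 → −10 °C; then 14, −78 → 0 °C
Reagents that add atoms: tert-butyl hydroperoxide, CC(C)(C)OO (the ynol oxygen); n-butyllithium, [Li]CCCC (lithium of intermediates 15 and 16 only)
Why: Oxidation of a lithium acetylide by the electrophilic oxygen of lithium tert-butyl peroxide gives the lithium ynolate, and the hard, bulky silyl triflate should silylate it on oxygen and not on carbon, the triisopropylsilyl group making the ynol ether robust enough to isolate.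

Step 7
Reactants: 12 2-(3-benzyloxy-4-methoxyphenyl)-6-(2-diazoacetyl)-4H-pyran-4-one; 17 (triisopropylsilyloxy)acetylene
Product: 22 3'-O-benzyl-7-O-triisopropylsilyldiosmetin, via pyranonylketene 18 (not isolated), via silyloxycyclobutenone 19 (not isolated), via dienylketene 20 (not isolated), via keto tautomer 21 (not isolated)
Conditions: hν (medium-pressure Hg lamp, Pyrex filter), 17 (2.5 equiv), ClCH2CH2Cl, rt; then 80 °C
Reagents that add atoms: none
Why: Light expels N2 from 12 and the pyranonyl group migrates in a Wolff rearrangement (C8–C8a) to ketene 18, whose electrophilic carbonyl carbon (future C5) is attacked by the nucleophilic unsubstituted carbon of 17 (C6) while the ketene α-carbon (C8) joins the silyloxy carbon (C7), giving cyclobutenone 19. Four-electron electrocyclic opening of 19 is reversible, so material funnels through the cyclisable geometry 20, and thermal disrotatory six-electron electrocyclisation onto pyranone C5 (future C4a) closes ring A as dienone 21, which enolises to the chelated 5-hydroxyl of 22. The closest known reaction type is the Danheiser benzannulation in its photochemical Wolff variant, established for aryl, heteroaryl and alkenyl diazomethyl ketones with silyloxyalkynes. No stereocentre is created, because the sp3 centres of 19 and 21 are lost on aromatisation. The step needs the correct orientation of the (2+2) addition, secured by the polarisation of the silyloxyalkyne, and a single site of closure, secured because pyranone C6 has only one carbon neighbour, the other being the ring oxygen. The hydrogen-bonded 5-hydroxyl is a poor nucleophile and should not be acylated by the ketene intermediates.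

Step 8
Reactants: 22 3'-O-benzyl-7-O-triisopropylsilyldiosmetin
Product: 23 3'-O-benzyldiosmetin
Conditions: Bu4NF (1.1 equiv), AcOH (1.1 equiv), THF, 0 °C
Reagents that add atoms: none
Why: Fluoride cleaves the aryl silyl ether rapidly because the acidic 7-phenoxide is a good leaving group, the acetic acid buffer protects the flavone from basic side reactions, and the benzyl and methyl ethers are inert.

Step 9
Reactants: 23 3'-O-benzyldiosmetin
Product: 24 diosmetin
Conditions: H2 (1 atm), 10% Pd/C, THF/MeOH, rt
Reagents that add atoms: none
Why: Hydrogenolysis of the benzylic C–O bond on Pd/C is much faster than reduction of the conjugated C2=C3 bond of a flavone, and the aryl methyl ether is untouched.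

Step 10
Reactants: 24 diosmetin
Product: 25 luteolin 4'-methyl ether 7,3'-disulfate
Conditions: SO3·pyridine (6 equiv), pyridine, rt → 40 °C; then sulfonic acid cation-exchange resin (H+ form), H2O/MeOH, 0 °C, lyophilise
Reagents that add atoms: sulfur trioxide–pyridine complex, O=S(=O)([O-])[n+]1ccccc1
Why: O-sulfonation by the SO3–amine complex should take the acidic 7-hydroxyl and the ordinary 3'-phenol, while the 5-hydroxyl, locked in a hydrogen bond to the C4 carbonyl, is too poor a nucleophile to react under these mild conditions.

**Compound list**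

1 | 3-hydroxy-4-methoxyacetophenone | CC(=O)c1ccc(OC)c(O)c1 | starting material
2 | benzyl bromide | BrCc1ccccc1 | starting material
3 | 3-benzyloxy-4-methoxyacetophenone | CC(=O)c1ccc(OC)c(OCc2ccccc2)c1 | intermediate
4 | ethyl acetate | CCOC(C)=O | starting material
5 | 1-(3-benzyloxy-4-methoxyphenyl)butane-1,3-dione | CC(=O)CC(=O)c1ccc(OC)c(OCc2ccccc2)c1 | intermediate
6 | diethyl oxalate | CCOC(=O)C(=O)OCC | starting material
7 | ethyl 6-(3-benzyloxy-4-methoxyphenyl)-2,4,6-trioxohexanoate (triketo ester, not isolated) | CCOC(=O)C(=O)CC(=O)CC(=O)c1ccc(OC)c(OCc2ccccc2)c1 | intermediate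
8 | ethyl 6-(3-benzyloxy-4-methoxyphenyl)-4-oxo-4H-pyran-2-carboxylate | CCOC(=O)c1cc(=O)cc(-c2ccc(OC)c(OCc3ccccc3)c2)o1 | intermediate
9 | 6-(3-benzyloxy-4-methoxyphenyl)-4-oxo-4H-pyran-2-carboxylic acid | OC(=O)c1cc(=O)cc(-c2ccc(OC)c(OCc3ccccc3)c2)o1 | intermediate
10 | diazomethane | C=[N+]=[N-] | starting material
11 | 6-(3-benzyloxy-4-methoxyphenyl)-4-oxo-4H-pyran-2-carbonyl chloride (acid chloride, not isolated) | O=C(Cl)c1cc(=O)cc(-c2ccc(OC)c(OCc3ccccc3)c2)o1 | intermediate
12 | 2-(3-benzyloxy-4-methoxyphenyl)-6-(2-diazoacetyl)-4H-pyran-4-one | COc1ccc(-c2cc(=O)cc(C(=O)C=[N+]=[N-])o2)cc1OCc1ccccc1 | intermediate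
13 | acetylene | C#C | starting material
14 | triisopropylsilyl trifluoromethanesulfonate | CC(C)[Si](C(C)C)(C(C)C)OS(=O)(=O)C(F)(F)F | starting material
15 | lithium acetylide (not isolated) | [Li+].[C-]#C | intermediate
16 | lithium ethynolate (not isolated) | [Li+].[O-]C#C | intermediate
17 | (triisopropylsilyloxy)acetylene | C#CO[Si](C(C)C)(C(C)C)C(C)C | intermediate
18 | [6-(3-benzyloxy-4-methoxyphenyl)-4-oxo-4H-pyran-2-yl]ketene (not isolated) | O=C=Cc1cc(=O)cc(-c2ccc(OC)c(OCc3ccccc3)c2)o1 | intermediate
19 | 4-[6-(3-benzyloxy-4-methoxyphenyl)-4-oxo-4H-pyran-2-yl]-3-(triisopropylsilyloxy)cyclobut-2-en-1-one (racemic, not isolated) | O=C1C=C(O[Si](C(C)C)(C(C)C)C(C)C)C1c1cc(=O)cc(-c2ccc(OC)c(OCc3ccccc3)c2)o1 | intermediate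
20 | dienylketene with the ketene-bearing carbon and the pyranonyl group cis across the C=C bond (E by priority, not isolated) | O=C=C/C(O[Si](C(C)C)(C(C)C)C(C)C)=C\c1cc(=O)cc(-c2ccc(OC)c(OCc3ccccc3)c2)o1 | intermediate
21 | 4a-H keto tautomer of 22 (racemic cyclohexadienone, not isolated) | O=C1C=C(O[Si](C(C)C)(C(C)C)C(C)C)C=C2OC(c3ccc(OC)c(OCc4ccccc4)c3)=CC(=O)C12 | intermediate
22 | 3'-O-benzyl-7-O-triisopropylsilyldiosmetin (2-(3-benzyloxy-4-methoxyphenyl)-5-hydroxy-7-(triisopropylsilyloxy)-4H-chromen-4-one) | COc1ccc(-c2cc(=O)c3c(O)cc(O[Si](C(C)C)(C(C)C)C(C)C)cc3o2)cc1OCc1ccccc1 | intermediate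
23 | 3'-O-benzyldiosmetin (2-(3-benzyloxy-4-methoxyphenyl)-5,7-dihydroxy-4H-chromen-4-one) | COc1ccc(-c2cc(=O)c3c(O)cc(O)cc3o2)cc1OCc1ccccc1 | intermediate
24 | diosmetin (5,7-dihydroxy-2-(3-hydroxy-4-methoxyphenyl)-4H-chromen-4-one) | COc1ccc(-c2cc(=O)c3c(O)cc(O)cc3o2)cc1O | intermediate
25 | luteolin 4'-methyl ether 7,3'-disulfate (diosmetin 7,3'-bis(hydrogen sulfate)) | COc1ccc(-c2cc(=O)c3c(O)cc(OS(=O)(=O)O)cc3o2)cc1OS(=O)(=O)O | target

**Summary**

Total step count: 10. Longest linear sequence: 9 steps (steps 1–5 and 7–10); step 6 is a one-step side branch.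

Steps most likely to fail:

1. Step 7. The diazoketone and, increasingly, the flavone product absorb the same light, so the Wolff rearrangement may stall, the pyranone may undergo its own photochemistry, or the ketene may dimerise before it meets the alkyne. The fallback builds ring C onto a preformed ring A. From 3, Claisen condensation with diethyl carbonate (NaH, toluene, reflux) would give ethyl 3-(3-benzyloxy-4-methoxyphenyl)-3-oxopropanoate F1. Heating it neat with commercial phloroglucinol (benzene-1,3,5-triol) at about 240 °C, a Mentzer-type phenol/β-keto ester condensation, should give 23 directly, and the route is rejoined at step 9.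

2. Step 6. Monolithium acetylide may disproportionate to Li2C2 on warming before it is oxidised, silylation may occur at carbon to give a silylketene, and the volatile, acid-sensitive product may be lost on isolation. The fallback blocks the alkyne terminus. From 14 and commercial (trimethylsilyl)acetylene, deprotonation with n-BuLi would give lithium (trimethylsilyl)acetylide F2, and oxidation with LiOOt-Bu would give lithium 2-(trimethylsilyl)ethynolate F3. Trapping with 14 would give the distillable 1-(triisopropylsilyloxy)-2-(trimethylsilyl)acetylene F4. Selective cleavage of the C–Si bond (K2CO3 cat., MeOH, 0 °C) would then return 17.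

3. Step 10. Sulfation may stop at a monosulfate, or the sulfate esters may be lost by acid hydrolysis during cation exchange and drying. The fallback uses a masked sulfate diester. From 24, 2,2,2-trichloroethyl chlorosulfate (Et3N, DMAP, THF) would give diosmetin 7,3'-bis(2,2,2-trichloroethyl sulfate) F5, which can be purified on silica as a neutral compound. Reductive unmasking (Zn, HCO2NH4, MeOH) and a cold cation exchange would give 25.

Further compounds
F1 | step 7 | ethyl 3-(3-benzyloxy-4-methoxyphenyl)-3-oxopropanoate | CCOC(=O)CC(=O)c1ccc(OC)c(OCc2ccccc2)c1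
F2 | step 6 | lithium (trimethylsilyl)acetylide | [Li+].[C-]#C[Si](C)(C)C
F3 | step 6 | lithium 2-(trimethylsilyl)ethynolate | [Li+].[O-]C#C[Si](C)(C)C
F4 | step 6 | 1-(triisopropylsilyloxy)-2-(trimethylsilyl)acetylene | C[Si](C)(C)C#CO[Si](C(C)C)(C(C)C)C(C)C
F5 | step 10 | diosmetin 7,3'-bis(2,2,2-trichloroethyl sulfate) | COc1ccc(-c2cc(=O)c3c(O)cc(OS(=O)(=O)OCC(Cl)(Cl)Cl)cc3o2)cc1OS(=O)(=O)OCC(Cl)(Cl)Cl
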